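All runs are simulated on assumed constants.

Doubling the starting material leaves the percent of target in place at equal times: 12.7% in dusk at 1.33 h against 12.8% in noon at 80.0 min, and 16.2% in dusk at 2.00 h against 16.0% in noon at 120 min, each pair within the scatter of 0.5 percentage points. So I treat target formation as first order in starting material, and one number can cross between charges. The noon reading at 25.0 min gives an early pseudo-first-order constant of 0.154 h⁻¹. Dusk at 10.0 h has reached 0.259 as the negative logarithm of the fraction not turned to target. Their quotient, 1.68 h, I call the working hours: the time the flask, at its early speed, would have needed to make what it made. Between 6.00 h and 10.0 h the same constant reads 0.00481 h⁻¹, far below the early one. The target read in dusk accounts for 4.56 mM of the 24 mM partner, so I suspect something else is taking partner.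

| flask | starting material | partner | second substrate | protic impurity | remark | time |
|---|---|---|---|---|---|---|
| dusk | 20 mM | 24 mM | 20 mM | 1 mM | run made earlier |  |
| noon | 40 mM | 24 mM | 20 mM | 1 mM | run made earlier |  |
| north | 20 mM | 24.0 mM | 20.0 mM | 1.00 mM | one stirred flow tank at steady state, fed with the mixture as stated, mean residence time 10 h |  |
| south-west | 20 mM | 24.0 mM | 20.0 mM | 1.00 mM | one stirred flow tank at steady state, fed with the mixture as stated, mean residence time 100 h |  |
| south | 20 mM | 24.0 mM | 20.0 mM | 1.00 mM | everything together in a closed stirred flask, run for 10 h | 10 h |
| north-east | 20 mM | 24.0 mM | 20.0 mM (fed, over 10.0 h) | 1.00 mM | a stirred flask in which second substrate is dosed at a steady rate over 10.0 h without added volume, worked up at 10 h | 10 h |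

dusk run (percent of the starting material charged)

| time / h | target / % |
|---|---|
| 0.833 | 10.9 |
| 1.33 | 12.7 |
| 2.00 | 16.2 |
| 4.00 | 19.2 |
| 6.00 | 21.3 |
| 10.0 | 22.8 |

noon run (percent of the starting material charged)

| time / min | target / % |
|---|---|
| 10.0 | 2.3 |
| 15.0 | 4.3 |
| 25.0 | 6.2 |
| 40.0 | 7.7 |
| 80.0 | 12.8 |
| 120 | 16.0 |

(standard deviation of a reading: 0.5 percentage points)

- the set-up with the highest amount of target at the outlet or at the end, in percent of the starting material put in ("none" if the first two lie within 2 percentage points) (north / south-west / south / north-east / none)
- amount of target at the outlet or at the end, in percent of the starting material put in, north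
- amount of target at the outlet or at the end, in percent of the starting material put in, south-west
- amount of target at the outlet or at the end, in percent of the starting material put in, south
- amount of target at the outlet or at the end, in percent of the starting material put in, north-east

- the stated concentrations are those of everything mixed, before any reaction; amounts are the same in each set-up
- the analysis behind the earlier runs scatters by 0.5 percentage points, standard deviation
- the feed brings no volume worth counting
- the earlier runs were made in a closed, stirred flask

The next run hangs on whether the working hours can be stretched. Dosing feeds on average 10.0 mM of second substrate over 10.0 h, against 20.0 mM charged at once. If second substrate is what takes partner, I estimate the working hours at twice those of dusk, 3.36 h, and north-east at 40.4%. That is my own figure, and it beats dusk's 22.8% by 18 points, beyond the margin of 2 points, so I dose.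

The forecast also picks north-east, but higher than I do: 48%, between 32% and 60%, on the ground that “partner survives longest”. It puts south at 23%, north at 25.5% and south-west at 35%.

The flasks give 17.9% in north, 22.3% in south-west, 22.9% in south and 35.4% in north-east, so north-east leads.

    starting material + partner → target (k = 9.19 L mol⁻¹ h⁻¹)
    second substrate + partner → second product (k = 7.40 L mol⁻¹ h⁻¹)
    starting material + second substrate → cross product (k = 25.5 L mol⁻¹ h⁻¹)
    2 partner → homo dimer (k = 8.14 L mol⁻¹ h⁻¹)
    target ⇌ isomer of the product (K = 0.114, k = 0.188 h⁻¹)
    partner + protic impurity → quenched reagent (k = 3160 L mol⁻¹ h⁻¹)

North-east's 35.4% is 2.84 h of working hours, more than the 1.68 h of dusk but less than the doubling I reckoned. In south, with the other concentrations as charged, starting material has a half-life of 1.4 h by the step to cross product alone and 3.1 h by the step to target alone. So at those concentrations in south, the step to cross product takes 69.8% of the starting material lost through these two steps.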